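You cannot take more other capture product out of a flask than you charged second nucleophile, one being spent per turnover, and the dawn run stands at that wall, reading 0.0686 M of product against 0.070 M charged. So count turnovers: the flask's cover is 70.0%, the second nucleophile charged per substrate charged.

| flask | substrate | first nucleophile | second nucleophile | remark | time |
|---|---|---|---|---|---|
| autumn | 0.067 M | 0.11 M | 0.070 M | run made earlier |  |
| dawn | 0.15 M | 0.11 M | 0.070 M | run made earlier |  |
| flask | 0.10 M | 0.110 M | 0.0700 M |  | 2.0 d |

| run | time / h | target / % | other capture product / % |
|---|---|---|---|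
| autumn | 2.50 | 4.8 | 89.1 |
| autumn | 4.00 | 2.6 | 90.6 |
| autumn | 8.00 | 3.1 | 90.4 |
| autumn | 15.0 | 3.1 | 88.9 |
| autumn | 30.0 | 1.3 | 90.6 |
| dawn | 2.50 | 13.2 | 44.7 |
| dawn | 4.00 | 14.2 | 46.1 |
| dawn | 8.00 | 11.9 | 45.4 |
| dawn | 15.0 | 12.8 | 47.1 |
| dawn | 30.0 | 14.3 | 45.3 |

(scatter of a reading: 1 percentage point)

* share of target in target plus other capture product at 1.0 min
* share of target in target plus other capture product at 2.0 d

- the earlier runs were read with a standard deviation of 1 percentage point

The autumn run looks nearly the same as the flask, with 0.067 M of substrate where the flask has 0.10 M and the same nucleophile charges, yet its cover is 104%, so second nucleophile exceeds substrate there, and its readings average 89.9% of other capture product and 2.98% of target, a ratio of 3.31%. In the flask the charge of second nucleophile falls short of the substrate, which makes it the limiting reagent for other capture product, so I expect that product to stop at the cover, with 0.0300 M of substrate finding no second nucleophile. Dawn has 0.0800 M of such leftover substrate and reads 0.0199 M of target; after taking away what the autumn ratio accounts for, that is 22.1% of the leftover. Carried to the flask, this gives 0.00894 M of target, so I commit to a share of 11.3% at 2.0 d, and for 1.0 min I take over the share read from the autumn plateau, 3.21%, as a rough figure.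

The forecast gives 2.2% (1.2% to 4%) at 1.0 min and, higher than my figure, 22.3% (19% to 25%) at 2.0 d, saying of the first nucleophile that remains that it “pairs up to form target”.

The flask gives 4.42% at 1.0 min and 10.4% at 2.0 d, by these steps:

    second nucleophile + intermediate → other capture product (k = 62.0 M⁻¹ s⁻¹)
    2 first nucleophile → homo dimer (k = 0.0160 M⁻¹ s⁻¹)
    first nucleophile + intermediate → target (k = 1.90 M⁻¹ s⁻¹)
    intermediate → solvolysis product (k = 0.110 s⁻¹)
    substrate + target → side product (k = 0.00390 M⁻¹ s⁻¹)
    substrate → intermediate (k = 0.00180 s⁻¹)

At 2.00 d the flask holds 70.0% of other capture product, level with its cover of 70.0%, with second nucleophile at 0% and target at 8.14%. In the neighbouring flask charged with 0.40 M of substrate, the other charges held, the cover shrinks to 17.5%, and other capture product ends at 17.5%.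

All runs were generated by integration on assumed constants; scatter was added.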